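Take one ratio to the flask: the burn, −ln f divided by P, where f is the fraction of free monomer left at a run's last reading and P is the pre-initiator charged. You have three finished runs and one flask to call.

| flask | free monomer | pre-initiator | remark | time |
|---|---|---|---|---|
| north-east | 0.020 M | 0.34 mM | run made earlier |  |
| west | 0.020 M | 0.75 mM | run made earlier |  |
| south-east | 0.040 M | 0.50 mM | run made earlier |  |
| flask | 0.020 M | 0.50 mM |  | 50 min |

- north-east (time / min: monomer in chains / %, free monomer / %): 4.00: 2, 97; 6.00: 3, 95; 12.0: 10, 91; 20.0: 11, 90; 30.0: 14, 90; 50.0: 13, 88
- west (time / min: monomer in chains / %, free monomer / %): 3.00: 4, 97; 10.0: 14, 84; 20.0: 21, 78; 25.0: 24, 78; 40.0: 22, 77; 50.0: 23, 76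
- south-east (time / min: monomer in chains / %, free monomer / %): 4.00: 2, 94; 8.00: 8, 92; 15.0: 12, 86; 25.0: 15, 85; 50.0: 19, 84

(readings scatter by 1.5 percentage points)

- the average divides the monomer in chains by the number of chains begun, living and dead together
- the earlier runs do not show the number of chains; that part of a forecast is a guess

- average number of monomer units in a chain (chains begun, living or dead) at 50 min
- part of the free monomer that has reacted at 50 min

The north-east, west and south-east runs give burns of 0.376 mM⁻¹, 0.366 mM⁻¹ and 0.349 mM⁻¹, although the south-east run holds twice the free monomer. Their mean, B = 0.364 mM⁻¹, is the burn you carry.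

Now keep the books for the flask, as my own reckoning. Free monomer ends at 88%, 76% and 84% of its charge in those runs, so I book pre-initiator as the limiting reagent. First entry: each pre-initiator begins one chain, which is a guess, since the runs do not show the number of chains. Second entry: by B, the flask's 0.50 mM should burn about 16.6% of the free monomer. To close: monomer in chains over chains begun gives an average of 6.65.

The forecast gives 17% reacted and an average of 10, a higher average than mine, on the ground that “Incomplete activation raises this”.

The flask gives 17.5% reacted and an average of 7.01.

    free monomer + initiator → living end + monomer in chains (k = 140 M⁻¹ min⁻¹)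
    free monomer + living end → monomer in chains + living end, rate k2*[living end]*[free monomer] (k = 60.0 M⁻¹ min⁻¹)
    monomer in chains + living end → free monomer + living end, rate k3*[living end] as long as [monomer in chains] is above zero (k = 0.0610 min⁻¹)
    living end → dead end (k = 0.170 min⁻¹)
    pre-initiator → initiator (k = 0.160 min⁻¹)

The flask's own burn is 0.385 mM⁻¹. At 50.0 min the flask's pre-initiator stands at 0.034% of its charge; with initiator at 1.25 × 10⁻⁸ M, living end at 1.12 × 10⁻⁶ M and dead end at 4.99 × 10⁻⁴ M, the books close at 0.500 mM against the charge of 0.50 mM. The falling level of pre-initiator is one reason the flask's average reaches 7.01: in the same run with that level held, it stands at 3.98.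

For a neighbour flask with 0.0020 M of pre-initiator and all else as in the flask, B gives 51.7% reacted; that neighbour gives 54.0%, with an average of 5.40.

All runs stem from a simulated flask for an exercise, and the scatter is random.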